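All runs were computed for substances that don't exist, and the scatter is random.

**The decision.** Feed the X. That is my choice among these flasks, and it rests on one count.

| setting | west | south-west | north-east | noon | autumn | midnight |
|---|---|---|---|---|---|---|
| X | 0.10 M | 0.10 M | 0.10 M | 0.10 M | 0.10 M | 0.10 M (fed, over 20 min) |
| J | 0.11 M | 0.055 M | 0.22 M | 0.110 M (fed, over 20 min) | 0.110 M | 0.110 M |
| Q | 0.050 M | 0.050 M | 0.050 M | 0.0500 M | 0.0500 M | 0.0500 M |
| Z | 0.74 µM | 0.74 µM | 0.74 µM | 0.74 µM | 0.74 µM | 0.74 µM |
| remark | run made earlier | run made earlier | run made earlier | all else is in the flask from the start; the feed brings no volume worth counting | everything together at the start | all else is in the flask from the start; the feed brings no volume worth counting |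
| time |  |  |  | 30 min | 30 min | 30 min |

- the best flask by amount of E, in percent of the X charged; "all alike" if 1.5 percentage points covers them all (noon / autumn / midnight / all alike)
- amount of E at the end, in percent of the X charged, noon
- amount of E at the end, in percent of the X charged, autumn
- amount of E at the end, in percent of the X charged, midnight

- the numbers in the tables scatter by 0.3 percentage points (one standard deviation)

| west: time / min | west: E / % | south-west: time / min | south-west: E / % | north-east: time / min | north-east: E / % |
|---|---|---|---|---|---|
| 1.33 | 5.3 | 6.00 | 21.2 | 2.50 | 10.3 |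
| 4.00 | 15.8 | 12.0 | 38.4 | 8.00 | 32.6 |
| 6.00 | 23.8 | 20.0 | 51.2 | 12.0 | 48.2 |
| 10.0 | 38.2 | 25.0 | 53.7 | 20.0 | 73.5 |
| 15.0 | 55.3 | 30.0 | 54.2 | 30.0 | 77.6 |
| 20.0 | 68.6 | 40.0 | 54.3 | 40.0 | 77.4 |

(readings scatter by 0.3 percentage points)

**Standing time.** North-east ends at 77.4 % of E although its J exceeds its X, so 22.6 % of the X went elsewhere. I assume that this loss goes with the X present, and I count standing time: the mean share of the charge of X present, times the minutes. North-east's E reaches 73.5 % at 20.0 min, so at that pace its plateau comes at 21.1 min. I draw X as a straight line down to that moment, which makes standing time 10.5 min, half of that. Lost share over standing time gives 0.0215 min⁻¹, my loss constant.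

**The feed.** Late in north-east, E rises by 25 percentage points in 8.00 min, a pace at which a whole charge takes 31.6 min. I lend that pace to midnight. It is slower than the feed, so by my count X builds to 36.8 % when the feed ends, then drains. Midnight's standing time comes to 5.81 min, shorter than north-east's, and the loss constant turns it into a loss of 12.5 %. What I buy is selectivity, E against that loss. My count leaves 87.5 % for E and X together, and its drain ends after the asked 30 min, so some X still stands then. Noon has its X in from the start, as autumn has, so I expect no gain there.

**The forecast.** It names midnight: noon 70 % (65 % to 76 %), autumn 77 % (75 % to 80 %), midnight 80 % (74 % to 87 %). Its ground for midnight is “X stays low, so less is lost”.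

**The flasks.** Noon gives 72.0 %, autumn 76.3 % and midnight 81.9 %, so midnight is best.

    X + Z ⇌ D (K = 29.0 L mol⁻¹, k = 33000 L mol⁻¹ s⁻¹)
    J + D ⇌ G (K = 170 L mol⁻¹, k = 1.10 × 10⁵ L mol⁻¹ s⁻¹)
    G → Z + E (k = 100 s⁻¹)
    X + Q → L (k = 0.0110 L mol⁻¹ s⁻¹)

**The gap.** The loss of X + Q to L is the largest single effect on the gap of 10 points between midnight and noon: with that step taken away, the gap is 1.2 points. Midnight's mean X over the feed, 0.0182 M, is a standing time of 3.64 min, which the loss constant turns into 7.81 %, and the flask holds 10.7 % of L at 20.0 min. Noon's mean X, 0.0564 M, turns into 24.2 %, and that flask holds 26.3 % of L at 20.0 min.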